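**Retrosynthetic overview**

1. Labels: ring A = C2(=C1H2)–C3–C4(OH)–C5(Br)–C6(Me2)–C7(spiro); ring B = C7–C8–C9–C10(Me)(Cl)–C11(Br)–C12. The strategy rests on the homoallylic alcohol of ring A (exocyclic methylene C1 on C2, methylene C3, carbinol C4), the retron of a type-two carbonyl-ene reaction; cutting C3–C4 gives α-bromo aldehyde 24, with the isopropenyl group and the aldehyde chain both on C7.
2. 24 ⇐ aldehyde 23 by enamine-catalysed α-bromination (C5); the isopropenyl group ⇐ methylenation of a C7 acetyl group.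
3. Ring B halogens ⇐ bromolactonisation of a C7 carboxylic acid onto the C10=C11 alkene (C11–Br anti to the carboxyl), then replacement of the tertiary C10–O by chloride with retention.
4. C7/C6 (adjacent quaternary carbons) ⇐ Ireland–Claisen rearrangement of a prenyl ester on a symmetric 4-oxocyclohexane ketal; C7 becomes a stereocentre by enantioselective enolisation of the ketone.
5. Ring order: ring B is present in the starting material; ring A is closed in the last step.

Key step: step 14

Assumption: the (R,R)-lithium amide is taken to enolise ketone 9 in the same topological sense as it does 4-tert-butylcyclohexanone (large substituent equatorial); if the sense proved opposite, the (S,S)-amine would be used with no other change.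

**Route**

Step 1
Reactants: 1 1,4-dioxaspiro[4.5]decane-8-carboxylic acid; 2 1-bromo-3-methylbut-2-ene
Product: 3 3-methylbut-2-en-1-yl 1,4-dioxaspiro[4.5]decane-8-carboxylate
Conditions: K2CO3, DMF, rt
Reagents that add atoms: none
Why: O-alkylation of the carboxylate by the primary allylic bromide (SN2 esterification) is fast under these mild basic conditions and leaves the ketal untouched.

Step 2
Reactants: 3 3-methylbut-2-en-1-yl 1,4-dioxaspiro[4.5]decane-8-carboxylate
Product: 6 8-(2-methylbut-3-en-2-yl)-1,4-dioxaspiro[4.5]decane-8-carboxylic acid, via silyl ketene acetal 4 (not isolated), via trimethylsilyl ester 5 (not isolated)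
Conditions: LiN(i-Pr)2, THF, −78 °C; Me3SiCl; −78 → 65 °C; aqueous work-up (dilute citric acid)
Reagents that add atoms: chlorotrimethylsilane, C[Si](C)(C)Cl (its atoms remain only in 4 and 5)
Why: Ireland–Claisen rearrangement of the silyl ketene acetal joins C7 to the dimethyl-substituted allyl terminus through a six-membered transition state and so makes the two adjacent quaternary carbons C7 and C6 in one step; no stereocentre arises because the ring is still symmetric.

Step 3
Reactants: 6 8-(2-methylbut-3-en-2-yl)-1,4-dioxaspiro[4.5]decane-8-carboxylic acid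
Product: 9 5,5-dimethyl-2-oxaspiro[5.5]undecane-1,9-dione, via alkylborane 7 (not isolated), via hydroxy acid 8 (not isolated)
Conditions: 9-BBN (2.5 equiv), THF, 0 °C → rt; NaOH, H2O2, 0 °C; 2 M HCl, THF, rt
Reagents that add atoms: 9-borabicyclo[3.3.1]nonane, [H]B1C2CCCC1CCC2 (boron remains only in 7); hydrogen peroxide, OO; water, O
Why: Anti-Markovnikov hydroboration–oxidation of the only alkene gives the primary alcohol at C4 (the acid is carried as its acyloxyborane), and acidification hydrolyses the ketal and closes the δ-lactone, which masks C4–OH and the C7 carboxyl together.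

Step 4
Reactants: 9 5,5-dimethyl-2-oxaspiro[5.5]undecane-1,9-dione
Product: 11 (6R)-5,5-dimethyl-1-oxo-2-oxaspiro[5.5]undec-8-en-9-yl trifluoromethanesulfonate, via lithium enolate 10 (not isolated)
Conditions: lithium bis[(1R)-1-phenylethyl]amide (from the amine and n-BuLi), LiCl, THF, −78 °C; PhNTf2, −78 → 0 °C
Reagents that add atoms: lithium bis[(1R)-1-phenylethyl]amide, C[C@H](c1ccccc1)N([Li])[C@H](C)c1ccccc1 (lithium remains only in 10); N-phenylbis(trifluoromethanesulfonimide), O=S(=O)(N(c1ccccc1)S(=O)(=O)C(F)(F)F)C(F)(F)F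
Why: Enantioselective deprotonation of a prochiral 4,4-disubstituted cyclohexanone by a chiral lithium amide removes one of the two enantiotopic axial α-protons, and O-triflation of the enolate fixes the C10=C11 double bond, which makes C7 stereogenic with the (R) configuration under the stated assumption.

Step 5
Reactants: 11 (6R)-5,5-dimethyl-1-oxo-2-oxaspiro[5.5]undec-8-en-9-yl trifluoromethanesulfonate
Product: 12 (6R)-5,5,9-trimethyl-2-oxaspiro[5.5]undec-8-en-1-one
Conditions: MeMgBr, Fe(acac)3 (5 mol%), THF/NMP, −30 °C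
Reagents that add atoms: methylmagnesium bromide, C[Mg]Br
Why: Iron-catalysed cross-coupling of an alkenyl triflate with a methyl Grignard reagent is fast at low temperature and should outrun addition to the hindered lactone carbonyl, putting the C10 methyl group in place without touching C7.

Step 6
Reactants: 12 (6R)-5,5,9-trimethyl-2-oxaspiro[5.5]undec-8-en-1-one
Product: 15 (1R)-1-{4-[(tert-butyldiphenylsilyl)oxy]-2-methylbutan-2-yl}-4-methylcyclohex-3-ene-1-carboxylic acid, via potassium hydroxy carboxylate 13 (not isolated), via silyl ester 14 (not isolated)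
Conditions: KOH, EtOH/H2O, reflux; evaporate; t-BuPh2SiCl (2.2 equiv), imidazole, DMF, rt; AcOH/THF/H2O
Reagents that add atoms: potassium hydroxide, [K+].[OH-]; tert-butyl(chloro)diphenylsilane, CC(C)(C)[Si](Cl)(c1ccccc1)c1ccccc1
Why: Saponification opens the lactone, silylation of the salt caps the C4 alcohol before it can relactonise, and the labile silyl ester is hydrolysed on work-up, freeing the C7 carboxylic acid for the next step.

Step 7
Reactants: 15 (1R)-1-{4-[(tert-butyldiphenylsilyl)oxy]-2-methylbutan-2-yl}-4-methylcyclohex-3-ene-1-carboxylic acid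
Product: 16 (1S,4R,6S)-6-bromo-4-{4-[(tert-butyldiphenylsilyl)oxy]-2-methylbutan-2-yl}-1-methyl-2-oxabicyclo[2.2.2]octan-3-one
Conditions: NBS, NaHCO3, MeCN/H2O, 0 °C, dark
Reagents that add atoms: N-bromosuccinimide, O=C1CCC(=O)N1Br
Why: Bromolactonisation: the C7 carboxylate can reach only its own face of ring B and opens the bromonium ion at the tertiary carbon C10 (Markovnikov, bridged δ-lactone), so C10–O is cis to the carboxyl carbon and C11–Br is delivered anti to it, which sets C10 and C11 relative to C7; recrystallisation of this lactone, if it is crystalline, offers a point for raising enantiomeric purity.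

Step 8
Reactants: 16 (1S,4R,6S)-6-bromo-4-{4-[(tert-butyldiphenylsilyl)oxy]-2-methylbutan-2-yl}-1-methyl-2-oxabicyclo[2.2.2]octan-3-one
Product: 18 1-[(1R,3S,4S)-3-bromo-1-{4-[(tert-butyldiphenylsilyl)oxy]-2-methylbutan-2-yl}-4-hydroxy-4-methylcyclohexyl]ethan-1-one, via lithium hemiketal 17 (not isolated)
Conditions: MeLi (1.1 equiv), THF, −78 °C; AcOH, −78 °C
Reagents that add atoms: methyllithium, [Li]C
Why: Mono-addition of MeLi to the lactone carbonyl gives a lithium hemiketal that should survive until the cold acidic quench (lactone-to-methyl-ketone conversion); in the freed bromohydrin the C10–OH and C11–Br are trans-diequatorial, an arrangement that cannot close to an epoxide.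

Step 9
Reactants: 18 1-[(1R,3S,4S)-3-bromo-1-{4-[(tert-butyldiphenylsilyl)oxy]-2-methylbutan-2-yl}-4-hydroxy-4-methylcyclohexyl]ethan-1-one
Product: 20 1-[(1R,3S,4S)-3-bromo-1-{4-[(tert-butyldiphenylsilyl)oxy]-2-methylbutan-2-yl}-4-chloro-4-methylcyclohexyl]ethan-1-one, via chlorosulfite 19 (not isolated)
Conditions: SOCl2, Et2O, −20 → 0 °C
Reagents that add atoms: thionyl chloride, O=S(Cl)Cl
Why: The chlorosulfite of the tertiary alcohol ionises and returns chloride to C10 from the face the oxygen left (SNi-type internal return), while the neighbouring C11 bromine can bridge to the developing cation and screens the opposite face, so C–O should be replaced by C–Cl with retention to give the trans-diequatorial bromochloride.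

Step 10
Reactants: 20 1-[(1R,3S,4S)-3-bromo-1-{4-[(tert-butyldiphenylsilyl)oxy]-2-methylbutan-2-yl}-4-chloro-4-methylcyclohexyl]ethan-1-one
Product: 21 tert-butyl{3-[(1S,3S,4S)-3-bromo-4-chloro-4-methyl-1-(prop-1-en-2-yl)cyclohexyl]-3-methylbutoxy}diphenylsilane
Conditions: Cp2TiMe2, toluene/THF, 65 °C, dark
Reagents that add atoms: dimethyltitanocene, [CH3-].[CH3-].[Ti+4].c1cc[cH-]c1.c1cc[cH-]c1
Why: Petasis methylenation: the small, non-basic titanium methylidene formed on heating Cp2TiMe2 converts hindered, enolisable methyl ketones into 1,1-disubstituted alkenes and should leave the equatorial secondary bromide, the tertiary chloride and the silyl ether untouched.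

Step 11
Reactants: 21 tert-butyl{3-[(1S,3S,4S)-3-bromo-4-chloro-4-methyl-1-(prop-1-en-2-yl)cyclohexyl]-3-methylbutoxy}diphenylsilane
Product: 22 3-[(1S,3S,4S)-3-bromo-4-chloro-4-methyl-1-(prop-1-en-2-yl)cyclohexyl]-3-methylbutan-1-ol
Conditions: Bu4NF, AcOH (1:1), THF, rt
Reagents that add atoms: none
Why: Fluoride-mediated silyl ether cleavage frees the primary alcohol, and buffering with acetic acid keeps the medium too weakly basic for dehydrohalogenation.

Step 12
Reactants: 22 3-[(1S,3S,4S)-3-bromo-4-chloro-4-methyl-1-(prop-1-en-2-yl)cyclohexyl]-3-methylbutan-1-ol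
Product: 23 3-[(1S,3S,4S)-3-bromo-4-chloro-4-methyl-1-(prop-1-en-2-yl)cyclohexyl]-3-methylbutanal
Conditions: Dess–Martin periodinane, NaHCO3, CH2Cl2, 0 °C → rt
Reagents that add atoms: none
Why: Dess–Martin oxidation takes the primary alcohol to the aldehyde under neutral conditions that spare the alkene and both halides.

Step 13
Reactants: 23 3-[(1S,3S,4S)-3-bromo-4-chloro-4-methyl-1-(prop-1-en-2-yl)cyclohexyl]-3-methylbutanal
Product: 24 (2S)-2-bromo-3-[(1S,3S,4S)-3-bromo-4-chloro-4-methyl-1-(prop-1-en-2-yl)cyclohexyl]-3-methylbutanal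
Conditions: (S)-α,α-diphenylprolinol trimethylsilyl ether (20 mol%), 4,4-dibromo-2,6-di-tert-butylcyclohexa-2,5-dien-1-one, PhCO2H (20 mol%), CH2Cl2/pentane, −40 °C; short cold silica plug, used at once
Reagents that add atoms: 4,4-dibromo-2,6-di-tert-butylcyclohexa-2,5-dien-1-one, CC(C)(C)C1=CC(Br)(Br)C=C(C(C)(C)C)C1=O
Why: Enamine-catalysed α-bromination of an aldehyde: the (S)-diarylprolinol silyl ether forms the E-enamine and shields one of its faces, so bromine should enter C5 from the other face to give the (2S) bromide under catalyst control, as is known for 3,3-dimethylbutanal-type aldehydes, while the mild dienone reagent should not attack the isopropenyl group.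

Step 14
Reactants: 24 (2S)-2-bromo-3-[(1S,3S,4S)-3-bromo-4-chloro-4-methyl-1-(prop-1-en-2-yl)cyclohexyl]-3-methylbutanal
Product: 25 (2S,3S,6S,8S,9S)-2,8-dibromo-9-chloro-1,1,9-trimethyl-5-methylidenespiro[5.5]undecan-3-ol
Conditions: methylaluminium bis(4-bromo-2,6-di-tert-butylphenoxide) (1.2 equiv, from Me3Al and the phenol), CH2Cl2, −78 °C
Reagents that add atoms: none
Why: The bulky aluminium Lewis acid activates the α-bromo aldehyde, C3 of the isopropenyl group adds to C4 and a hydrogen of the C1 methyl group passes to oxygen, an intramolecular type-two carbonyl-ene reaction of the kind known to turn δ,ε-unsaturated aldehydes into 3-methylenecyclohexanols. Ring A closes as a six-membered ring by C3–C4 bond formation, exo with respect to the carbonyl group, with the ene double bond moving to the exocyclic C2=C1 position. The new stereocentre C4 is controlled by the C5 bromine stereocentre in a chair transition state: bromine equatorial with the aluminium-bound oxygen equatorial gives the trans bromohydrin, and the Cornforth-type chair with bromine and oxygen both axial leads to the same trans isomer. Only the closed chair with axial oxygen and equatorial bromine, the arrangement favoured by small alkylaluminium chlorides, would give the cis isomer, and the very large aryloxide ligands are chosen to disfavour it. The step needs chemoselectivity for the isopropenyl group (secured because ring B is saturated), hydrogen transfer from the methyl group only (secured because C7 is quaternary), and trans diastereoselectivity (secured by the C5 configuration together with the bulk of the Lewis acid).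

**Compound list**

1 | 1,4-dioxaspiro[4.5]decane-8-carboxylic acid | OC(=O)C1CCC2(CC1)OCCO2 | starting material
2 | 1-bromo-3-methylbut-2-ene (prenyl bromide) | CC(C)=CCBr | starting material
3 | 3-methylbut-2-en-1-yl 1,4-dioxaspiro[4.5]decane-8-carboxylate | CC(C)=CCOC(=O)C1CCC2(CC1)OCCO2 | intermediate
4 | 8-{[(3-methylbut-2-en-1-yl)oxy][(trimethylsilyl)oxy]methylidene}-1,4-dioxaspiro[4.5]decane (silyl ketene acetal) | CC(C)=CCOC(O[Si](C)(C)C)=C1CCC2(CC1)OCCO2 | intermediate
5 | trimethylsilyl 8-(2-methylbut-3-en-2-yl)-1,4-dioxaspiro[4.5]decane-8-carboxylate | C[Si](C)(C)OC(=O)C1(CCC2(CC1)OCCO2)C(C)(C)C=C | intermediate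
6 | 8-(2-methylbut-3-en-2-yl)-1,4-dioxaspiro[4.5]decane-8-carboxylic acid | OC(=O)C1(CCC2(CC1)OCCO2)C(C)(C)C=C | intermediate
7 | 9-borabicyclo[3.3.1]nonan-9-yl 8-[4-(9-borabicyclo[3.3.1]nonan-9-yl)-2-methylbutan-2-yl]-1,4-dioxaspiro[4.5]decane-8-carboxylate (alkylborane, acid held as acyloxyborane) | O=C(OB1C2CCCC1CCC2)C3(CCC4(CC3)OCCO4)C(C)(C)CCB5C6CCCC5CCC6 | intermediate
8 | 8-(4-hydroxy-2-methylbutan-2-yl)-1,4-dioxaspiro[4.5]decane-8-carboxylic acid | OC(=O)C1(CCC2(CC1)OCCO2)C(C)(C)CCO | intermediate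
9 | 5,5-dimethyl-2-oxaspiro[5.5]undecane-1,9-dione | O=C1OCCC(C)(C)C12CCC(=O)CC2 | intermediate
10 | lithium (6R)-5,5-dimethyl-1-oxo-2-oxaspiro[5.5]undec-8-en-9-olate | O=C1OCCC(C)(C)[C@]12CCC(O[Li])=CC2 | intermediate
11 | (6R)-5,5-dimethyl-1-oxo-2-oxaspiro[5.5]undec-8-en-9-yl trifluoromethanesulfonate | O=C1OCCC(C)(C)[C@]12CCC(OS(=O)(=O)C(F)(F)F)=CC2 | intermediate
12 | (6R)-5,5,9-trimethyl-2-oxaspiro[5.5]undec-8-en-1-one | O=C1OCCC(C)(C)[C@]12CCC(C)=CC2 | intermediate
13 | potassium (1R)-1-(4-hydroxy-2-methylbutan-2-yl)-4-methylcyclohex-3-ene-1-carboxylate | [K+].[O-]C(=O)[C@]1(C(C)(C)CCO)CCC(C)=CC1 | intermediate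
14 | tert-butyldiphenylsilyl (1R)-1-{4-[(tert-butyldiphenylsilyl)oxy]-2-methylbutan-2-yl}-4-methylcyclohex-3-ene-1-carboxylate | CC(C)(C)[Si](c1ccccc1)(c1ccccc1)OC(=O)[C@]2(C(C)(C)CCO[Si](c3ccccc3)(c3ccccc3)C(C)(C)C)CCC(C)=CC2 | intermediate
15 | (1R)-1-{4-[(tert-butyldiphenylsilyl)oxy]-2-methylbutan-2-yl}-4-methylcyclohex-3-ene-1-carboxylic acid | OC(=O)[C@]1(C(C)(C)CCO[Si](c2ccccc2)(c2ccccc2)C(C)(C)C)CCC(C)=CC1 | intermediate
16 | (1S,4R,6S)-6-bromo-4-{4-[(tert-butyldiphenylsilyl)oxy]-2-methylbutan-2-yl}-1-methyl-2-oxabicyclo[2.2.2]octan-3-one | CC(C)(C)[Si](c1ccccc1)(c1ccccc1)OCCC(C)(C)[C@]23CC[C@](C)(OC2=O)[C@@H](Br)C3 | intermediate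
17 | lithium (1S,4R,6S)-6-bromo-4-{4-[(tert-butyldiphenylsilyl)oxy]-2-methylbutan-2-yl}-1,3-dimethyl-2-oxabicyclo[2.2.2]octan-3-olate (hemiketal carbon undefined) | CC(C)(C)[Si](c1ccccc1)(c1ccccc1)OCCC(C)(C)[C@]23CC[C@](C)(OC2(C)O[Li])[C@@H](Br)C3 | intermediate
18 | 1-[(1R,3S,4S)-3-bromo-1-{4-[(tert-butyldiphenylsilyl)oxy]-2-methylbutan-2-yl}-4-hydroxy-4-methylcyclohexyl]ethan-1-one | CC(=O)[C@]1(C(C)(C)CCO[Si](c2ccccc2)(c2ccccc2)C(C)(C)C)CC[C@](C)(O)[C@@H](Br)C1 | intermediate
19 | (1S,2S,4R)-4-acetyl-2-bromo-4-{4-[(tert-butyldiphenylsilyl)oxy]-2-methylbutan-2-yl}-1-methylcyclohexyl chlorosulfite | CC(=O)[C@]1(C(C)(C)CCO[Si](c2ccccc2)(c2ccccc2)C(C)(C)C)CC[C@](C)(OS(Cl)=O)[C@@H](Br)C1 | intermediate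
20 | 1-[(1R,3S,4S)-3-bromo-1-{4-[(tert-butyldiphenylsilyl)oxy]-2-methylbutan-2-yl}-4-chloro-4-methylcyclohexyl]ethan-1-one | CC(=O)[C@]1(C(C)(C)CCO[Si](c2ccccc2)(c2ccccc2)C(C)(C)C)CC[C@](C)(Cl)[C@@H](Br)C1 | intermediate
21 | tert-butyl{3-[(1S,3S,4S)-3-bromo-4-chloro-4-methyl-1-(prop-1-en-2-yl)cyclohexyl]-3-methylbutoxy}diphenylsilane | CC(=C)[C@]1(C(C)(C)CCO[Si](c2ccccc2)(c2ccccc2)C(C)(C)C)CC[C@](C)(Cl)[C@@H](Br)C1 | intermediate
22 | 3-[(1S,3S,4S)-3-bromo-4-chloro-4-methyl-1-(prop-1-en-2-yl)cyclohexyl]-3-methylbutan-1-ol | CC(=C)[C@]1(C(C)(C)CCO)CC[C@](C)(Cl)[C@@H](Br)C1 | intermediate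
23 | 3-[(1S,3S,4S)-3-bromo-4-chloro-4-methyl-1-(prop-1-en-2-yl)cyclohexyl]-3-methylbutanal | CC(=C)[C@]1(C(C)(C)CC=O)CC[C@](C)(Cl)[C@@H](Br)C1 | intermediate
24 | (2S)-2-bromo-3-[(1S,3S,4S)-3-bromo-4-chloro-4-methyl-1-(prop-1-en-2-yl)cyclohexyl]-3-methylbutanal | CC(=C)[C@]1(C(C)(C)[C@H](Br)C=O)CC[C@](C)(Cl)[C@@H](Br)C1 | intermediate
25 | (2S,3S,6S,8S,9S)-2,8-dibromo-9-chloro-1,1,9-trimethyl-5-methylidenespiro[5.5]undecan-3-ol | C=C1C[C@H](O)[C@@H](Br)C(C)(C)[C@]12CC[C@](C)(Cl)[C@@H](Br)C2 | target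

**Totals and risks**

Total step count: 14. Longest linear sequence: 14 steps (1 to 25).

Step 14 (closure of ring A). The risk is poor facial selectivity at C4: if the closed chair with axial oxygen competes, the cis bromohydrin forms. Stepwise loss of a proton from C3 to give the endocyclic alkene is a lesser concern. The fallback sets out from 24 and returns at 25. The cyclisation is run with Me2AlCl in CH2Cl2 at −78 °C, where type-two carbonyl-ene closures favour the axial alcohol, so as to form the C4 epimer (2S,3R,6S,8S,9S)-2,8-dibromo-9-chloro-1,1,9-trimethyl-5-methylidenespiro[5.5]undecan-3-ol F1 on purpose. Mitsunobu inversion with chloroacetic acid, PPh3 and diisopropyl azodicarboxylate (toluene, 0 °C → rt) displaces the axial oxygen from the equatorial side and gives (2S,3S,6S,8S,9S)-2,8-dibromo-9-chloro-1,1,9-trimethyl-5-methylidenespiro[5.5]undecan-3-yl chloroacetate F2. Thiourea and NaHCO3 in EtOH at 50 °C then remove the chloroacetyl group without a base strong enough to close an epoxide, giving 25.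

Step 9 (C10–OH to C10–Cl). The risks are loss of configuration at C10 through an open cation, elimination to alkenes, or entry of chloride at C11 with interchange of the two halogens. The fallback sets out from 16 and returns at 20. The tertiary alkyl–oxygen bond of the lactone is cleaved directly with HCl gas and ZnCl2 (cat.) in CH2Cl2 at 0 °C, as tert-butyl esters are cleaved by HCl, with the anti C11 bromine assisting ionisation. This gives (1R,3S,4S)-3-bromo-1-{4-[(tert-butyldiphenylsilyl)oxy]-2-methylbutan-2-yl}-4-chloro-4-methylcyclohexane-1-carboxylic acid F3. (COCl)2 with cat. DMF converts it into (1R,3S,4S)-3-bromo-1-{4-[(tert-butyldiphenylsilyl)oxy]-2-methylbutan-2-yl}-4-chloro-4-methylcyclohexane-1-carbonyl chloride F4, and Me2CuLi in Et2O at −78 °C gives methyl ketone 20.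

Step 13 (α-bromination). The risks are slow enamine formation at the neopentyl-type aldehyde, insufficient catalyst control over the C5 face, and erosion of C5 by enolisation of the α-bromo aldehyde before use. The fallback sets out from 23 and returns at 24, and moves the bromination to an auxiliary-controlled imide enolate.
- Pinnick oxidation (NaClO2, NaH2PO4, 2-methylbut-2-ene, t-BuOH/H2O) gives 3-[(1S,3S,4S)-3-bromo-4-chloro-4-methyl-1-(prop-1-en-2-yl)cyclohexyl]-3-methylbutanoic acid F5.
- t-BuCOCl and Et3N in THF at −20 °C give 3-[(1S,3S,4S)-3-bromo-4-chloro-4-methyl-1-(prop-1-en-2-yl)cyclohexyl]-3-methylbutanoic 2,2-dimethylpropanoic anhydride F6.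
- The lithium salt of (4S)-4-benzyl-1,3-oxazolidin-2-one converts it into (4S)-4-benzyl-3-{3-[(1S,3S,4S)-3-bromo-4-chloro-4-methyl-1-(prop-1-en-2-yl)cyclohexyl]-3-methylbutanoyl}-1,3-oxazolidin-2-one F7.
- Bu2BOTf and i-Pr2NEt in CH2Cl2 at −78 °C form the (Z)-dibutylboron enolate of that imide F8.
- NBS brominates the chelated enolate on the face away from the benzyl group, as in the known bromination of the 3,3-dimethylbutanoyl imide, to give (4S)-4-benzyl-3-{(2S)-2-bromo-3-[(1S,3S,4S)-3-bromo-4-chloro-4-methyl-1-(prop-1-en-2-yl)cyclohexyl]-3-methylbutanoyl}-1,3-oxazolidin-2-one F9.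
- LiBH4 in Et2O/MeOH at 0 °C releases (2S)-2-bromo-3-[(1S,3S,4S)-3-bromo-4-chloro-4-methyl-1-(prop-1-en-2-yl)cyclohexyl]-3-methylbutan-1-ol F10.
- Dess–Martin oxidation gives 24.

Further compounds
F1 | step 14 | (2S,3R,6S,8S,9S)-2,8-dibromo-9-chloro-1,1,9-trimethyl-5-methylidenespiro[5.5]undecan-3-ol | C=C1C[C@@H](O)[C@@H](Br)C(C)(C)[C@]12CC[C@](C)(Cl)[C@@H](Br)C2
F2 | step 14 | (2S,3S,6S,8S,9S)-2,8-dibromo-9-chloro-1,1,9-trimethyl-5-methylidenespiro[5.5]undecan-3-yl chloroacetate | C=C1C[C@H](OC(=O)CCl)[C@@H](Br)C(C)(C)[C@]12CC[C@](C)(Cl)[C@@H](Br)C2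
F3 | step 9 | (1R,3S,4S)-3-bromo-1-{4-[(tert-butyldiphenylsilyl)oxy]-2-methylbutan-2-yl}-4-chloro-4-methylcyclohexane-1-carboxylic acid | OC(=O)[C@]1(C(C)(C)CCO[Si](c2ccccc2)(c2ccccc2)C(C)(C)C)CC[C@](C)(Cl)[C@@H](Br)C1
F4 | step 9 | (1R,3S,4S)-3-bromo-1-{4-[(tert-butyldiphenylsilyl)oxy]-2-methylbutan-2-yl}-4-chloro-4-methylcyclohexane-1-carbonyl chloride | ClC(=O)[C@]1(C(C)(C)CCO[Si](c2ccccc2)(c2ccccc2)C(C)(C)C)CC[C@](C)(Cl)[C@@H](Br)C1
F5 | step 13 | 3-[(1S,3S,4S)-3-bromo-4-chloro-4-methyl-1-(prop-1-en-2-yl)cyclohexyl]-3-methylbutanoic acid | CC(=C)[C@]1(C(C)(C)CC(O)=O)CC[C@](C)(Cl)[C@@H](Br)C1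
F6 | step 13 | 3-[(1S,3S,4S)-3-bromo-4-chloro-4-methyl-1-(prop-1-en-2-yl)cyclohexyl]-3-methylbutanoic 2,2-dimethylpropanoic anhydride | CC(=C)[C@]1(C(C)(C)CC(=O)OC(=O)C(C)(C)C)CC[C@](C)(Cl)[C@@H](Br)C1
F7 | step 13 | (4S)-4-benzyl-3-{3-[(1S,3S,4S)-3-bromo-4-chloro-4-methyl-1-(prop-1-en-2-yl)cyclohexyl]-3-methylbutanoyl}-1,3-oxazolidin-2-one | CC(=C)[C@]1(C(C)(C)CC(=O)N2[C@@H](Cc3ccccc3)COC2=O)CC[C@](C)(Cl)[C@@H](Br)C1
F8 | step 13 | (Z)-dibutylboron enolate of F7 | CC(=C)[C@]1(C(C)(C)/C=C(\OB(CCCC)CCCC)N2[C@@H](Cc3ccccc3)COC2=O)CC[C@](C)(Cl)[C@@H](Br)C1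
F9 | step 13 | (4S)-4-benzyl-3-{(2S)-2-bromo-3-[(1S,3S,4S)-3-bromo-4-chloro-4-methyl-1-(prop-1-en-2-yl)cyclohexyl]-3-methylbutanoyl}-1,3-oxazolidin-2-one | CC(=C)[C@]1(C(C)(C)[C@H](Br)C(=O)N2[C@@H](Cc3ccccc3)COC2=O)CC[C@](C)(Cl)[C@@H](Br)C1
F10 | step 13 | (2S)-2-bromo-3-[(1S,3S,4S)-3-bromo-4-chloro-4-methyl-1-(prop-1-en-2-yl)cyclohexyl]-3-methylbutan-1-ol | CC(=C)[C@]1(C(C)(C)[C@H](Br)CO)CC[C@](C)(Cl)[C@@H](Br)C1
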